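**Remark on the chemistry:** the target has no stereocentre. The ortho ester carbon of 11 is formed as a racemate and becomes the planar ester carbon again in step 5. Compounds 1, 2 and 6 are taken as purchased. TBS stands for tert-butyl(dimethyl)silyl throughout.

## The problem

Compound 12, octadecyl 3-(2,4-dihydroxy-3-methoxyphenyl)propanoate, has one ring, a benzene with four contiguous substituents. C1 carries a three-carbon arm (benzylic C7, then C8 and the ester carbon C9), C2 a free hydroxyl, C3 a methoxy group and C4 a second free hydroxyl; C9 is esterified with a C18 alcohol. There is no stereocentre, so nothing has to be controlled in space. The task is one of regiochemistry and chemoselectivity: the arm must be attached at the one ring position next to the C2 oxygen, and the two phenols must be told apart from each other. The sensitive features are the electron-rich 2-methoxyresorcinol nucleus, which is easily oxidised and easily substituted twice, and the ortho-hydroxy dihydrocinnamate motif. Under acid or heat the C2 hydroxyl can close onto C9 to give a dihydrocoumarin with loss of the fatty alcohol, and the ester is open to hydrolysis and transesterification. The feature that makes the key step possible is the position of C7: it sits on C1, ortho to the C2 oxygen and para to the C4 oxygen. C7 can therefore be unmasked as the exocyclic methylene of a quinone methide, electrophilic at that carbon only. The C2 oxygen is then placed to close a six-membered ring onto C9, so a two-carbon ketene acetal can bring in C8 and C9 in one event, at the ester oxidation level and with the C18 chain attached.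

## Retrosynthesis

**12 from 11.** No carbon–carbon bond is cut. The target is read as the collapsed form of a cyclic ortho ester: the C2 oxygen is tied back to C9, and the two acidic oxygens (the C4 hydroxyl and the ortho ester hydroxyl) carry TBS groups, which gives chroman 11. A free diphenol or a lactone would be the neighbouring choices. Free phenols would destroy a silyl ketene acetal, and a lactone would need a separate ring opening with the fatty alcohol. The forward reaction must remove both silyl groups and let the tetrahedral carbon expel the aryl oxide, not the alkoxide, under conditions that do not lactonise 12.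

**11 from 5 and 8.** The C7–C8 bond and the bond from the C2 oxygen to C9 are cut together, as the reverse of a [4+2] addition. This leads to ortho-quinone methide 10 and silyl ketene acetal 8. Quinone methide 10 is traced to Mannich base 5 through its N-methyl ammonium salt 9, from which it is released by base. A cut at C1–C7 alone (acid-mediated alkylation of the arene with an acrylate) would pass through strong acid and a lactone. A cut at C8–C9 (carbonylation) needs a styrene and pressurised gas. The chosen cut splits 11 into a C10 arene part and a C20 ester part of matching polarity. The forward reaction must generate 10 slowly, without an acidic proton in the flask, and in the presence of excess 8.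

**8 from 6.** The O–Si bond is cut, leading through lithium enolate 7 to acetate 6. A TBS group is chosen over trimethylsilyl because acetate enolates partition between oxygen and carbon with the smaller silyl chloride. The TBS ketene acetal also transfers its silyl group to phenoxides more slowly and survives handling as a crude, non-distillable wax.

**5 from 4.** The O–Si bond on the C4 oxygen is cut, giving diol 4. The forward reaction must distinguish two phenols. The C2 hydroxyl lies between the methoxy group and the aminomethyl arm and is hydrogen-bonded to nitrogen. The C4 hydroxyl has a ring hydrogen as one neighbour and should take a bulky silyl group first.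

**4 from 1 and 2.** The C1–C7 bond is cut as a Mannich disconnection to diol 1 and iminium salt 2. The two open activated positions of 1 are equivalent, each ortho to one hydroxyl and para to the other. Regiochemistry is therefore not in question, and the forward reaction only has to stop after one substitution.

## Roads not taken

**Alternative 1:** The cut falls on the aryl–alkyl bond C1–C7 and on the C2–O bond, the latter replaced by a C2–B bond. In the forward step (4-chloro-2-methoxyphenoxy)tri(propan-2-yl)silane A1 is deprotonated at C2, between chlorine and methoxy, and loses chloride to give the C1–C2 aryne. Bromo[2-(1,3-dioxolan-2-yl)ethyl]magnesium A2 adds at C1, the carbon remote from the methoxy group. The arylmagnesium left at C2 is quenched with a pinacol borate to give {4-[2-(1,3-dioxolan-2-yl)ethyl]-2-methoxy-3-(4,4,5,5-tetramethyl-1,3,2-dioxaborolan-2-yl)phenoxy}tri(propan-2-yl)silane A3.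
- Merits: two substituents are set in one flask on a cheap guaiacol, the regiochemistry is dictated by the inductive effect of the methoxy group, and every intermediate is a robust non-phenolic compound.
- Weak points: A3 is far from the target. It still needs oxidation of the C–B bond, acetal hydrolysis, oxidation of the aldehyde (which will sit as a lactol with the new C2 hydroxyl), esterification with the fatty alcohol and desilylation. C9 arrives at the aldehyde level without the C18 chain. The aryne needs a strong amide base that can itself add to the aryne in competition with an alkyl Grignard reagent.
- Comparison: this road is better in the certainty with which the substitution pattern is fixed and in the stability of its intermediates. The chosen plan sets against it a symmetric arene 1 for which regiochemistry is not an issue, a C8–C9 unit delivered at the ester level with the chain in place, and about half the number of steps.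

**Alternative 2:** The cut falls on C8–C9 and on the bond from C9 to the alkoxy oxygen. In the forward step 1,3-bis(benzyloxy)-4-ethenyl-2-methoxybenzene A4, carbon monoxide and the C18 alcohol combine under Pd(OAc)2, a bulky chelating diphosphine and a sulfonic acid, through a palladium hydride cycle. The product is octadecyl 3-[2,4-bis(benzyloxy)-3-methoxyphenyl]propanoate A5, and hydrogenolysis would then give the target.
- Merits: it is convergent and atom-economical, the ester is formed with its final alkoxy group, and A5 is a storable, chromatographable compound.
- Weak points: styrenes tend toward the branched 2-arylpropanoate because the benzylic palladium alkyl is stabilised. The linear ester depends on the diphosphine and may erode with an electron-rich, ortho-substituted styrene. The alcohol is a waxy solid that cannot serve as solvent, which slows alcoholysis of the acyl palladium. A4 itself costs a formylation, a double benzylation and a methylenation, and the step needs carbon monoxide under pressure.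
- Comparison: in step count the two roads are about equal, and in robustness of intermediates this one is better, since 11 must be used crude. The chosen plan has no linear-versus-branched question because the quinone methide has a single electrophilic carbon. It also needs no pressurised toxic gas, and its deprotection coincides with the unveiling of the ester.

**Alternative 3:** The cut falls on the ring bond C3–C4, so the arene is built from an open chain. In the forward step the enolate of the methoxymethyl ketone in dioctadecyl 4-(2-methoxyacetyl)heptanedioate A6 attacks either of its two equivalent ester arms. This closes the carbocycle of octadecyl 3-(3-methoxy-2,4-dioxocyclohexyl)propanoate A7, which would then be dehydrogenated to the resorcinol.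
- Merits: it is independent of aromatic substitution chemistry, symmetry removes the choice between the esters, the arm left over is exactly the side chain with its octadecyl ester, and the oxygen pattern is encoded in the connectivity.
- Weak points: A6 has several enolisable sites. The ester α-carbons can close the diester backbone on itself in a Dieckmann reaction, and the ketone can enolise toward its methine. An alkoxide base can scramble the esters, and A7 is a mixture of epimers and enols. Aromatisation must remove four hydrogens under oxidising conditions that an electron-rich resorcinol tolerates poorly. A6 itself needs several steps.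
- Comparison: this road has no advantage in length or selectivity. The chosen plan starts from an arene that already holds the three oxygens and needs no oxidation step at all.

Key step: step 4

## Route

Step 1
Reactants: 1 2-methoxybenzene-1,3-diol; 2 N,N-dimethylmethyleneiminium iodide
Product: 4 4-[(dimethylamino)methyl]-2-methoxybenzene-1,3-diol, via hydroiodide salt 3 (not isolated)
Conditions: 2 (1.0 equiv), MeCN, 0 °C to rt; then aq. NaHCO3
Reagents that add atoms: none
Why: Aromatic Mannich aminomethylation with a preformed iminium salt; the two open activated positions of 1 are equivalent, so only one monoadduct is possible, and the product stays protonated as 3 until work-up, which damps the ring against a second substitution.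

Step 2
Reactants: 4 4-[(dimethylamino)methyl]-2-methoxybenzene-1,3-diol
Product: 5 3-{[tert-butyl(dimethyl)silyl]oxy}-6-[(dimethylamino)methyl]-2-methoxyphenol
Conditions: TBSCl (1.05 equiv), imidazole, CH2Cl2/DMF, −10 to 0 °C
Reagents that add atoms: tert-butyl(chloro)dimethylsilane, CC(C)(C)[Si](C)(C)Cl
Why: Phenol silylation under imidazole catalysis; the hydroxyl para to the aminomethyl arm has only one ortho substituent and should react first, while the other hydroxyl is flanked on both sides and tied to nitrogen by a hydrogen bond, and a tertiary amine is not consumed by a silyl chloride.

Step 3
Reactants: 6 octadecyl acetate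
Product: 8 tert-butyl(dimethyl){[1-(octadecyloxy)ethenyl]oxy}silane, via lithium enolate 7 (not isolated)
Conditions: LiN(iPr)2 (commercial solution, 1.1 equiv), THF, −78 °C; TBSCl, DMPU, −78 °C to rt; pentane, cold aq. NaHCO3 wash; used crude
Reagents that add atoms: tert-butyl(chloro)dimethylsilane, CC(C)(C)[Si](C)(C)Cl
Why: Kinetic ester enolisation followed by O-silylation of the enolate (silyl ketene acetal formation as in the Ireland–Claisen protocol); the bulky silyl chloride with the polar cosolvent should direct silicon to oxygen, not to carbon, and the low temperature holds back Claisen self-condensation of the acetate enolate.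

Step 4
Reactants: 5 3-{[tert-butyl(dimethyl)silyl]oxy}-6-[(dimethylamino)methyl]-2-methoxyphenol; 8 tert-butyl(dimethyl){[1-(octadecyloxy)ethenyl]oxy}silane
Product: 11 2,7-bis{[tert-butyl(dimethyl)silyl]oxy}-8-methoxy-2-(octadecyloxy)-3,4-dihydro-2H-chromene (racemic at C2), via ammonium iodide 9 (not isolated), via ortho-quinone methide 10 (not isolated)
Conditions: MeI (1.1 equiv), MeCN, rt, then evaporation; salt in CH2Cl2 added over 2 h to 8 (2.5 equiv), iPr2NEt (1.5 equiv), CH2Cl2, 0 °C to rt; pentane, filtration; used crude
Reagents that add atoms: none
Why: N-Methylation turns the dimethylamino group of 5 into a trimethylammonium leaving group (9); the amine base takes the phenolic proton and the phenoxide expels trimethylamine in a 1,4-elimination, releasing ortho-quinone methide 10 at or below room temperature. 10 is an electron-poor 1-oxadiene and 8 an electron-rich alkene, so they should combine in an inverse-electron-demand hetero-Diels–Alder reaction; the closest known reaction type is the [4+2] or Mukaiyama–Michael addition of ketene acetals and silyl ketene acetals to ortho-quinone methides generated from ortho-hydroxybenzyl ammonium salts or halides. Bond formation is asynchronous: the nucleophilic CH2 of 8 (the future C8) bonds to the exocyclic methylene C7 first, and the C2 oxygen then closes onto the ketene acetal carbon C9, with rearomatisation as the driving force. The one ring formed is the dihydropyran of the chroman, closed in the [4+2] mode; in the stepwise limit this is a 6-exo-trig attack of the phenoxide on the silyloxy(alkoxy)carbenium ion. The only new stereocentre is the ortho ester carbon; nothing controls it, it is formed racemic and it disappears in step 5. Regiochemistry is fixed by polarity, since only one orientation joins the nucleophilic terminus of 8 to the single electrophilic carbon of 10. Capture must outrun self-condensation of 10, which is secured by adding 9 slowly into an excess of 8 and by the C4 silyloxy group, which stabilises 10 as a vinylogous ester. No free phenol meets 8, because the C4 oxygen is silylated and the C2 proton is held by the amine base, so protodesilylation of the ketene acetal is suppressed.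

Step 5
Reactants: 11 2,7-bis{[tert-butyl(dimethyl)silyl]oxy}-8-methoxy-2-(octadecyloxy)-3,4-dihydro-2H-chromene
Product: 12 octadecyl 3-(2,4-dihydroxy-3-methoxyphenyl)propanoate
Conditions: TBAF (2.5 equiv), AcOH (3 equiv), THF, 0 °C to rt
Reagents that add atoms: none
Why: Fluoride desilylation of both silyl ethers; the tetrahedral oxyanion set free at the ortho ester carbon should collapse by expelling the aryl oxide, a far better leaving group than the alkoxide, which opens the ring to the octadecyl ester and frees the C2 phenol. Acetic acid keeps the medium near neutral so that 12 neither lactonises nor transesterifies.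

## Compound list

1 | 2-methoxybenzene-1,3-diol | COc1c(O)cccc1O | starting material
2 | N,N-dimethylmethyleneiminium iodide | C[N+](C)=C.[I-] | starting material
3 | 1-(2,4-dihydroxy-3-methoxyphenyl)-N,N-dimethylmethanaminium iodide (formed in the flask) | C[NH+](C)Cc1ccc(O)c(OC)c1O.[I-] | intermediate
4 | 4-[(dimethylamino)methyl]-2-methoxybenzene-1,3-diol | CN(C)Cc1ccc(O)c(OC)c1O | intermediate
5 | 3-{[tert-butyl(dimethyl)silyl]oxy}-6-[(dimethylamino)methyl]-2-methoxyphenol | CN(C)Cc1ccc(O[Si](C)(C)C(C)(C)C)c(OC)c1O | intermediate
6 | octadecyl acetate | CC(=O)OCCCCCCCCCCCCCCCCCC | starting material
7 | lithium 1-(octadecyloxy)ethen-1-olate (formed in the flask) | [Li+].C=C([O-])OCCCCCCCCCCCCCCCCCC | intermediate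
8 | tert-butyl(dimethyl){[1-(octadecyloxy)ethenyl]oxy}silane | C=C(O[Si](C)(C)C(C)(C)C)OCCCCCCCCCCCCCCCCCC | intermediate
9 | 1-(4-{[tert-butyl(dimethyl)silyl]oxy}-2-hydroxy-3-methoxyphenyl)-N,N,N-trimethylmethanaminium iodide (formed in the flask) | C[N+](C)(C)Cc1ccc(O[Si](C)(C)C(C)(C)C)c(OC)c1O.[I-] | intermediate
10 | 3-{[tert-butyl(dimethyl)silyl]oxy}-2-methoxy-6-methylidenecyclohexa-2,4-dien-1-one (formed in the flask) | C=C1C=CC(O[Si](C)(C)C(C)(C)C)=C(OC)C1=O | intermediate
11 | 2,7-bis{[tert-butyl(dimethyl)silyl]oxy}-8-methoxy-2-(octadecyloxy)-3,4-dihydro-2H-chromene, racemic at C2 | CCCCCCCCCCCCCCCCCCOC1(O[Si](C)(C)C(C)(C)C)CCc2ccc(O[Si](C)(C)C(C)(C)C)c(OC)c2O1 | intermediate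
12 | octadecyl 3-(2,4-dihydroxy-3-methoxyphenyl)propanoate | CCCCCCCCCCCCCCCCCCOC(=O)CCc1ccc(O)c(OC)c1O | target

## Summary and risks

Total step count: 5. Longest linear sequence: 4 steps (steps 1, 2, 4, 5); step 3 prepares the second partner for step 4.

**Step 4 (key step).** Three processes could defeat the capture:
- self-condensation of 10 faster than cycloaddition;
- transfer of the silyl group from 8 to the phenoxide of 9 before trimethylamine is lost, which would use up both partners;
- premature opening of the silyl ortho ester by silyl migration to the phenolic oxygen, which is harmless because step 5 converges on 12 anyway.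

The fallback sets out from 5 (through its salt 9, made as in step 4) and returns at 12. It replaces the neutral ketene acetal with a carbon acid that is present as its anion where the quinone methide is born. Salt 9 is heated with Meldrum's acid and Et3N in MeCN. Conjugate addition to 10 should give 5-[(4-{[tert-butyl(dimethyl)silyl]oxy}-2-hydroxy-3-methoxyphenyl)methyl]-2,2-dimethyl-1,3-dioxane-4,6-dione F1. The C2 phenol then acylates itself with loss of acetone to give 7-{[tert-butyl(dimethyl)silyl]oxy}-8-methoxy-2-oxo-3,4-dihydro-2H-chromene-3-carboxylic acid F2. Decarboxylation in hot pyridine leaves the lactone 7-{[tert-butyl(dimethyl)silyl]oxy}-8-methoxy-3,4-dihydro-2H-chromen-2-one F3. Octadecan-1-ol and NaH in THF at 0 °C open the aryl lactone, essentially irreversibly because an aryl oxide is released. An AcOH quench gives octadecyl 3-(4-{[tert-butyl(dimethyl)silyl]oxy}-2-hydroxy-3-methoxyphenyl)propanoate F4, and the conditions of step 5 then give 12. Partial loss of the aryl silyl group during the ring opening would be of no consequence.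

**Step 2.** Site selectivity between the two phenolic hydroxyls may be poor, or both may be silylated. The fallback sets out from 1 and returns at 5, and moves the differentiation of the oxygens ahead of the Mannich step. Monosilylation of symmetric 1 (TBSCl, 1 equiv, imidazole; statistical, with recovery of the diol) gives 3-{[tert-butyl(dimethyl)silyl]oxy}-2-methoxyphenol F5. Ortho-selective aminomethylation of its potassium phenoxide with 2 (K2CO3, CH2Cl2) then gives 5. The free hydroxyl steers the iminium ion to its own ortho position and the bulky silyl ether shields the other activated site.

**Step 5.** The tetrahedral intermediate may partition toward loss of the octadecyl oxide, or 12 may lactonise afterwards; both end in a lactone plus free fatty alcohol. The fallback sets out from 11 and returns at 12, and replaces kinetic collapse by equilibration under alkoxide. After the fluoride treatment the crude mixture contains the lactone 7-hydroxy-8-methoxy-3,4-dihydro-2H-chromen-2-one F6 together with the octadecan-1-ol that was expelled. It is treated with excess NaH in THF at 0 °C. The alkoxide of the liberated alcohol reopens the aryl lactone, driven by release of the aryl oxide, and an AcOH quench gives 12.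

**Step 1.** A second aminomethylation at the remaining activated position is possible, and the amphoteric amino diphenol may be lost during isolation. The fallback sets out from 1 and returns at 4, and uses an electrophile that deactivates the ring after one substitution. Vilsmeier–Haack formylation of 1 (POCl3, DMF, MeCN; aqueous hydrolysis) gives 2,4-dihydroxy-3-methoxybenzaldehyde F7. Reductive amination with dimethylamine and NaBH(OAc)3 then gives 4.

## Further compounds

F1 | step 4 | 5-[(4-{[tert-butyl(dimethyl)silyl]oxy}-2-hydroxy-3-methoxyphenyl)methyl]-2,2-dimethyl-1,3-dioxane-4,6-dione | CC1(C)OC(=O)C(Cc2ccc(O[Si](C)(C)C(C)(C)C)c(OC)c2O)C(=O)O1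
F2 | step 4 | 7-{[tert-butyl(dimethyl)silyl]oxy}-8-methoxy-2-oxo-3,4-dihydro-2H-chromene-3-carboxylic acid (racemic) | OC(=O)C1Cc2ccc(O[Si](C)(C)C(C)(C)C)c(OC)c2OC1=O
F3 | step 4 | 7-{[tert-butyl(dimethyl)silyl]oxy}-8-methoxy-3,4-dihydro-2H-chromen-2-one | O=C1CCc2ccc(O[Si](C)(C)C(C)(C)C)c(OC)c2O1
F4 | step 4 | octadecyl 3-(4-{[tert-butyl(dimethyl)silyl]oxy}-2-hydroxy-3-methoxyphenyl)propanoate | CCCCCCCCCCCCCCCCCCOC(=O)CCc1ccc(O[Si](C)(C)C(C)(C)C)c(OC)c1O
F5 | step 2 | 3-{[tert-butyl(dimethyl)silyl]oxy}-2-methoxyphenol | COc1c(O)cccc1O[Si](C)(C)C(C)(C)C
F6 | step 5 | 7-hydroxy-8-methoxy-3,4-dihydro-2H-chromen-2-one | COc1c(O)ccc2CCC(=O)Oc12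
F7 | step 1 | 2,4-dihydroxy-3-methoxybenzaldehyde | COc1c(O)ccc(C=O)c1O
A1 | alternative 1 | (4-chloro-2-methoxyphenoxy)tri(propan-2-yl)silane | COc1cc(Cl)ccc1O[Si](C(C)C)(C(C)C)C(C)C
A2 | alternative 1 | bromo[2-(1,3-dioxolan-2-yl)ethyl]magnesium | Br[Mg]CCC1OCCO1
A3 | alternative 1 | {4-[2-(1,3-dioxolan-2-yl)ethyl]-2-methoxy-3-(4,4,5,5-tetramethyl-1,3,2-dioxaborolan-2-yl)phenoxy}tri(propan-2-yl)silane | COc1c(O[Si](C(C)C)(C(C)C)C(C)C)ccc(CCC2OCCO2)c1B1OC(C)(C)C(C)(C)O1
A4 | alternative 2 | 1,3-bis(benzyloxy)-4-ethenyl-2-methoxybenzene | C=Cc1ccc(OCc2ccccc2)c(OC)c1OCc1ccccc1
A5 | alternative 2 | octadecyl 3-[2,4-bis(benzyloxy)-3-methoxyphenyl]propanoate | CCCCCCCCCCCCCCCCCCOC(=O)CCc1ccc(OCc2ccccc2)c(OC)c1OCc1ccccc1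
A6 | alternative 3 | dioctadecyl 4-(2-methoxyacetyl)heptanedioate | COCC(=O)C(CCC(=O)OCCCCCCCCCCCCCCCCCC)CCC(=O)OCCCCCCCCCCCCCCCCCC
A7 | alternative 3 | octadecyl 3-(3-methoxy-2,4-dioxocyclohexyl)propanoate (epimer and enol mixture) | CCCCCCCCCCCCCCCCCCOC(=O)CCC1CCC(=O)C(OC)C1=O
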